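**Plan**

- Retrosynthesis: the bond between C6 of the chromene benzene ring and the adjacent carbonyl carbon of the 1,2-dione is cut with that carbon at the carbinol level, giving chromenol 10 and arylglyoxal 13. The C8–prenyl bond is then cut (back to a 5-O-prenyl ether), the C3=C4 alkene goes back to a C4 ketone, and the pyranone ring goes back to phloroglucinol and 3-methylbut-2-enoic acid.
- Forward: the pyranone ring is fused onto phloroglucinol first. Its C4 carbonyl is a temporary control element: it directs 7-O-methylation and then the Claisen–Cope transfer of prenyl from O5 to C8, and is finally removed as the C3=C4 alkene of the 2H-chromene.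
- Feature used by the key event: C6 is the only unsubstituted carbon of the benzene ring. It lies ortho to the free C5 hydroxyl and to the C7 methoxy group and para to the pyran oxygen O1, so the C5 magnesium phenoxide can deliver the glyoxal aldehyde carbon to C6.
- The carbinol is then oxidised to the second ketone and the silyl ether on the 4-hydroxyphenyl ring is removed last.
- Stereochemistry: the target has no stereocentre. The carbinol centre formed in step 8 is racemic and is erased in step 9.

Key step: step 8

Remark: the target is treated as the open-chain 1,2-diketone shown by its SMILES; ring-chain tautomerism with the cyclic hemiketal is not considered.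

**Route**

Step 1
Reactants: 1 phloroglucinol; 2 3-methylbut-2-enoic acid
Product: 3 5,7-dihydroxy-2,2-dimethylchroman-4-one
Conditions: MeSO3H, P2O5 (Eaton's reagent), 70 °C
Reagents that add atoms: none
Why: Friedel–Crafts acylation of the symmetrical triphenol followed by intramolecular oxa-Michael addition should close the pyranone ring, and the symmetry of 1 allows only one regioisomer.

Step 2
Reactants: 3 5,7-dihydroxy-2,2-dimethylchroman-4-one
Product: 4 5-hydroxy-7-methoxy-2,2-dimethylchroman-4-one
Conditions: MeI (1.1 equiv), K2CO3 (1.1 equiv), acetone, rt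
Reagents that add atoms: iodomethane, CI
Why: Williamson etherification should occur at the 7-OH, which is the more acidic hydroxyl (para to the carbonyl), while the 5-OH is held in a hydrogen bond to the C4 carbonyl.

Step 3
Reactants: 4 5-hydroxy-7-methoxy-2,2-dimethylchroman-4-one; 5 1-bromo-3-methylbut-2-ene (prenyl bromide)
Product: 6 7-methoxy-2,2-dimethyl-5-(3-methylbut-2-enyloxy)chroman-4-one
Conditions: K2CO3, DMF, 50 °C
Reagents that add atoms: none
Why: Williamson O-alkylation of the chelated phenol should proceed under polar aprotic conditions, which favour O- over C-alkylation of the phenoxide.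

Step 4
Reactants: 6 7-methoxy-2,2-dimethyl-5-(3-methylbut-2-enyloxy)chroman-4-one
Product: 8 5-hydroxy-7-methoxy-2,2-dimethyl-8-(3-methylbut-2-enyl)chroman-4-one, via ortho-dienone 7 (not isolated)
Conditions: Eu(fod)3 (10 mol%), CHCl3, 60 °C, sealed tube
Reagents that add atoms: none
Why: Domino Claisen–Cope rearrangement: the europium Lewis acid bound at the C4 carbonyl and ether oxygen should accelerate the [3,3] shift to C6 (the only free ortho carbon), and dienone 7 should undergo a second [3,3] shift to C8 before enolisation, a sequence precedented for 5-O-prenyl flavanones.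

Step 5
Reactants: 8 5-hydroxy-7-methoxy-2,2-dimethyl-8-(3-methylbut-2-enyl)chroman-4-one
Product: 10 7-methoxy-2,2-dimethyl-8-(3-methylbut-2-enyl)-2H-chromen-5-ol, via chroman-4-ol 9 (not isolated)
Conditions: NaBH4, THF–MeOH, 0 °C to rt; then p-TsOH·H2O (5 mol%), toluene, rt
Reagents that add atoms: none
Why: Hydride reduction of the aryl ketone followed by acid-catalysed E1 dehydration should give the chromene, because the C4 cation is stabilised by the ortho and para oxygens; the prenyl group has no free ortho hydroxyl and cannot cyclise.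

Step 6
Reactants: 11 4'-hydroxyacetophenone
Product: 12 4'-(triisopropylsilyloxy)acetophenone
Conditions: TIPSCl, imidazole, DMF, rt
Reagents that add atoms: chlorotriisopropylsilane, CC(C)[Si](Cl)(C(C)C)C(C)C
Why: Imidazole-promoted silylation of the phenol should give a hindered aryl silyl ether that survives the later oxidation and magnesium phenoxide steps.

Step 7
Reactants: 12 4'-(triisopropylsilyloxy)acetophenone
Product: 13 2-oxo-2-[4-(triisopropylsilyloxy)phenyl]acetaldehyde (anhydrous arylglyoxal)
Conditions: SeO2 (1.3 equiv), 1,4-dioxane–H2O (20:1), 90 °C; then azeotropic drying with toluene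
Reagents that add atoms: selenium dioxide, O=[Se]=O
Why: Riley oxidation of the aryl methyl ketone through its enol should give the glyoxal hydrate, which is dehydrated azeotropically; the only oxidisable C–H bonds are those of the acetyl group.

Step 8
Reactants: 10 7-methoxy-2,2-dimethyl-8-(3-methylbut-2-enyl)-2H-chromen-5-ol; 13 2-oxo-2-[4-(triisopropylsilyloxy)phenyl]acetaldehyde
Product: 15 2-hydroxy-2-[5-hydroxy-7-methoxy-2,2-dimethyl-8-(3-methylbut-2-enyl)-2H-chromen-6-yl]-1-[4-(triisopropylsilyloxy)phenyl]ethanone (racemic), via bromomagnesium phenoxide 14 (not isolated)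
Conditions: EtMgBr (1.0 equiv), Et2O, 0 °C; solvent exchange to toluene; 13 (1.2 equiv), 0 °C to rt; then H2O
Reagents that add atoms: none
Why: Deprotonation gives the magnesium phenoxide 14, whose magnesium binds the aldehyde oxygen of the glyoxal so that C6 attacks the formyl carbon through a six-membered cyclic transition state, and the resulting dienone rearomatises by proton loss to the magnesium chelate of 15. The closest known reaction type is the ortho-specific hydroxyalkylation of magnesium phenoxides with activated aldehydes (metal-template Friedel–Crafts hydroxyalkylation, as with glyoxylates and arylglyoxals). No ring is closed. The new carbinol stereocentre is formed without control as a racemate, which is acceptable because step 9 turns it into a carbonyl carbon. The step needs C- over O-attack, aldehyde over ketone attack and arene over alkene attack: C6 is the only unsubstituted ring carbon and is activated by the ortho C5–O–Mg, the ortho C7–OMe and the para O1, the formyl carbon is the more electrophilic and less hindered carbonyl, and the non-acidic magnesium template in toluene should leave the prenyl and chromene double bonds untouched. The adjacent ketone disfavours ionisation of the new benzylic carbinol, so diarylmethane formation is not expected.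

Step 9
Reactants: 15 2-hydroxy-2-[5-hydroxy-7-methoxy-2,2-dimethyl-8-(3-methylbut-2-enyl)-2H-chromen-6-yl]-1-[4-(triisopropylsilyloxy)phenyl]ethanone
Product: 16 1-[5-hydroxy-7-methoxy-2,2-dimethyl-8-(3-methylbut-2-enyl)-2H-chromen-6-yl]-2-[4-(triisopropylsilyloxy)phenyl]ethane-1,2-dione
Conditions: Cu(OAc)2·H2O (20 mol%), pyridine, O2 (1 atm), 40 °C
Reagents that add atoms: none
Why: Copper(II)-catalysed aerobic benzoin-to-benzil oxidation: Cu(II) should oxidise the chelated enediolate by two one-electron transfers and O2 returns Cu(I) to Cu(II); the acyloin tautomer and the cyclic hemiketal of 15 converge on the same diketone, and all ring carbons ortho and para to the phenol are substituted, so phenol coupling has no site.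

Step 10
Reactants: 16 1-[5-hydroxy-7-methoxy-2,2-dimethyl-8-(3-methylbut-2-enyl)-2H-chromen-6-yl]-2-[4-(triisopropylsilyloxy)phenyl]ethane-1,2-dione
Product: 17 1-[5-hydroxy-7-methoxy-2,2-dimethyl-8-(3-methylbut-2-enyl)-2H-chromen-6-yl]-2-(4-hydroxyphenyl)ethane-1,2-dione (target CNP0184805.0)
Conditions: TBAF (1.1 equiv), AcOH (1.2 equiv), THF, 0 °C
Reagents that add atoms: none
Why: Fluoride-mediated desilylation should be fast because the 4-acylphenoxide is a good leaving group on silicon, and the acetic acid buffer keeps the base-sensitive 1,2-diketone away from strong base.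

**Compound list**

1 | phloroglucinol | Oc1cc(O)cc(O)c1 | starting material
2 | 3-methylbut-2-enoic acid | CC(C)=CC(=O)O | starting material
3 | 5,7-dihydroxy-2,2-dimethylchroman-4-one | CC1(C)CC(=O)c2c(O)cc(O)cc2O1 | intermediate
4 | 5-hydroxy-7-methoxy-2,2-dimethylchroman-4-one | COc1cc(O)c2C(=O)CC(C)(C)Oc2c1 | intermediate
5 | 1-bromo-3-methylbut-2-ene (prenyl bromide) | CC(C)=CCBr | starting material
6 | 7-methoxy-2,2-dimethyl-5-(3-methylbut-2-enyloxy)chroman-4-one | COc1cc(OCC=C(C)C)c2C(=O)CC(C)(C)Oc2c1 | intermediate
7 | ortho-dienone: 7-methoxy-2,2-dimethyl-6-(2-methylbut-3-en-2-yl)-2,3-dihydrochromene-4,5(6H)-dione (racemic, transient) | COC1=CC2=C(C(=O)CC(C)(C)O2)C(=O)C1C(C)(C)C=C | intermediate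
8 | 5-hydroxy-7-methoxy-2,2-dimethyl-8-(3-methylbut-2-enyl)chroman-4-one | COc1cc(O)c2C(=O)CC(C)(C)Oc2c1CC=C(C)C | intermediate
9 | 7-methoxy-2,2-dimethyl-8-(3-methylbut-2-enyl)chroman-4,5-diol (racemic chroman-4-ol) | COc1cc(O)c2C(O)CC(C)(C)Oc2c1CC=C(C)C | intermediate
10 | 7-methoxy-2,2-dimethyl-8-(3-methylbut-2-enyl)-2H-chromen-5-ol | COc1cc(O)c2C=CC(C)(C)Oc2c1CC=C(C)C | intermediate
11 | 4'-hydroxyacetophenone | CC(=O)c1ccc(O)cc1 | starting material
12 | 4'-(triisopropylsilyloxy)acetophenone | CC(=O)c1ccc(O[Si](C(C)C)(C(C)C)C(C)C)cc1 | intermediate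
13 | 2-oxo-2-[4-(triisopropylsilyloxy)phenyl]acetaldehyde | O=CC(=O)c1ccc(O[Si](C(C)C)(C(C)C)C(C)C)cc1 | intermediate
14 | bromomagnesium 7-methoxy-2,2-dimethyl-8-(3-methylbut-2-enyl)-2H-chromen-5-olate | COc1cc(O[Mg]Br)c2C=CC(C)(C)Oc2c1CC=C(C)C | intermediate
15 | 2-hydroxy-2-[5-hydroxy-7-methoxy-2,2-dimethyl-8-(3-methylbut-2-enyl)-2H-chromen-6-yl]-1-[4-(triisopropylsilyloxy)phenyl]ethanone (racemic) | COc1c(CC=C(C)C)c2c(c(O)c1C(O)C(=O)c1ccc(O[Si](C(C)C)(C(C)C)C(C)C)cc1)C=CC(C)(C)O2 | intermediate
16 | 1-[5-hydroxy-7-methoxy-2,2-dimethyl-8-(3-methylbut-2-enyl)-2H-chromen-6-yl]-2-[4-(triisopropylsilyloxy)phenyl]ethane-1,2-dione | COc1c(CC=C(C)C)c2c(c(O)c1C(=O)C(=O)c1ccc(O[Si](C(C)C)(C(C)C)C(C)C)cc1)C=CC(C)(C)O2 | intermediate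
17 | 1-[5-hydroxy-7-methoxy-2,2-dimethyl-8-(3-methylbut-2-enyl)-2H-chromen-6-yl]-2-(4-hydroxyphenyl)ethane-1,2-dione | COc1c(CC=C(C)C)c2c(c(O)c1C(=O)C(=O)c1ccc(O)cc1)C=CC(C)(C)O2 | target

**Summary**

Total step count: 10. Longest linear sequence: 8 steps (steps 1–5, 8, 9, 10).

Steps most likely to fail:

1. Step 8. The hindered C6 may react slowly, the glyoxal may undergo a carbonyl-ene reaction with the prenyl alkene, or the adduct may cyclodehydrate to a benzofuranone. The fallback replaces the phenoxide-directed substitution by a preformed aryllithium. It sets out from 10, which is brominated at C6 (NBS, CH2Cl2, −78 °C) to 6-bromo-7-methoxy-2,2-dimethyl-8-(3-methylbut-2-enyl)-2H-chromen-5-ol F1. Treatment of F1 with n-BuLi (2.2 equiv, THF, −78 °C) should form the lithium phenoxide and exchange bromine for lithium, and the aryllithium should add to the aldehyde carbon of 13. The fallback comes back to the route at 15.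

2. Step 9. The copper/oxygen system may oxidise the electron-rich phenol or chromene, or cleave the C–C bond of the diketone. The fallback masks the phenol and uses a non-metal oxidant. It sets out from 15, which is silylated at the more acidic phenolic hydroxyl (TBSCl 1.05 equiv, imidazole, DMF, 0 °C) to 2-[5-(tert-butyldimethylsilyloxy)-7-methoxy-2,2-dimethyl-8-(3-methylbut-2-enyl)-2H-chromen-6-yl]-2-hydroxy-1-[4-(triisopropylsilyloxy)phenyl]ethanone F2. Oxidation with Dess–Martin periodinane (NaHCO3, CH2Cl2, 0 °C) should give 1-[5-(tert-butyldimethylsilyloxy)-7-methoxy-2,2-dimethyl-8-(3-methylbut-2-enyl)-2H-chromen-6-yl]-2-[4-(triisopropylsilyloxy)phenyl]ethane-1,2-dione F3. TBAF/AcOH in THF then removes both silyl groups, and the fallback comes back to the route at 17.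

3. Step 5. The ortho-hydroxybenzylic alcohol may be over-reduced through an ortho-quinone methide to the chroman, or the electron-rich chromene may dimerise under acid. The fallback avoids both hydride and acid. It sets out from 8, which is condensed with p-toluenesulfonyl hydrazide (EtOH, cat. AcOH, reflux) to 5-hydroxy-7-methoxy-2,2-dimethyl-8-(3-methylbut-2-enyl)chroman-4-one p-toluenesulfonylhydrazone F4. A Shapiro reaction of F4 (MeLi 3.5 equiv, THF, 0 °C to rt, then water) should give the C3=C4 alkene, and the fallback comes back to the route at 10.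

**Further compounds**

F1 | step 8 | 6-bromo-7-methoxy-2,2-dimethyl-8-(3-methylbut-2-enyl)-2H-chromen-5-ol | COc1c(Br)c(O)c2C=CC(C)(C)Oc2c1CC=C(C)C
F2 | step 9 | 2-[5-(tert-butyldimethylsilyloxy)-7-methoxy-2,2-dimethyl-8-(3-methylbut-2-enyl)-2H-chromen-6-yl]-2-hydroxy-1-[4-(triisopropylsilyloxy)phenyl]ethanone | COc1c(CC=C(C)C)c2c(c(O[Si](C)(C)C(C)(C)C)c1C(O)C(=O)c1ccc(O[Si](C(C)C)(C(C)C)C(C)C)cc1)C=CC(C)(C)O2
F3 | step 9 | 1-[5-(tert-butyldimethylsilyloxy)-7-methoxy-2,2-dimethyl-8-(3-methylbut-2-enyl)-2H-chromen-6-yl]-2-[4-(triisopropylsilyloxy)phenyl]ethane-1,2-dione | COc1c(CC=C(C)C)c2c(c(O[Si](C)(C)C(C)(C)C)c1C(=O)C(=O)c1ccc(O[Si](C(C)C)(C(C)C)C(C)C)cc1)C=CC(C)(C)O2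
F4 | step 5 | 5-hydroxy-7-methoxy-2,2-dimethyl-8-(3-methylbut-2-enyl)chroman-4-one p-toluenesulfonylhydrazone | COc1cc(O)c2C(=NNS(=O)(=O)c3ccc(C)cc3)CC(C)(C)Oc2c1CC=C(C)C
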